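## Retrosynthetic overview

1. The target is traced back to the 7-en-6-one **23** (ring B). Its 6,8-dienolate takes the 7α-oxygen and fixes C8=C9, α-face hydride then gives 6β-OH, and acylation and desilylation finish the route.
2. Ring B of **23** comes from one operation that joins the ring A vinyllithium **18** (C5 nucleophile) to cyclobutenone **14**, which holds C6–C9 and the whole side chain. 1,2-Addition makes C5–C6; 4π opening of the C6–C9 σ bond and 6π closure make C9–C10.
3. Enabling feature: ring B is a cyclohexene with oxygen on C6 next to ring-fusion C5 and unsaturation at C7–C9. At the 7-en-6-one level, C10=C5–C6(O)=C7–C8=C9 is a trienolate that is latent in a C6–C9-bonded cyclobutenolate.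
4. Cyclobutenone **14** comes from a ketene (Wolff) plus ethoxyacetylene [2+2], then MeLi/H3O+; the acid comes from a Johnson–Claisen rearrangement. Vinyllithium **18** comes from 2,2,6-trimethylcyclohexanone by a Shapiro reaction.
5. Ring order: ring A is bought, the four-membered ring is temporary, and ring B closes last (step 8). The cascade gives the racemate, so the absolute configuration is selected by a CBS kinetic resolution of the enone (step 9), which gives up half of the material.

Key step: step 8

Remark: labdane numbering is used throughout (ring A = C1–C5 and C10; ring B = C5–C10; side chain C11–C16; methyls C17–C20).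

## Route

Step 1
Reactants: 1 (tert-butyldimethylsilyloxy)acetaldehyde; 2 isopropenylmagnesium bromide
Product: 3 rac-1-(tert-butyldimethylsilyloxy)-3-methylbut-3-en-2-ol
Conditions: THF, −78 → 0 °C; aq NH4Cl
Reagents that add atoms: none
Why: Grignard 1,2-addition to the aldehyde; the new carbinol centre is racemic and is erased in step 2.

Step 2
Reactants: 3 rac-1-(tert-butyldimethylsilyloxy)-3-methylbut-3-en-2-ol; 4 triethyl orthoacetate
Product: 6 ethyl (E)-6-(tert-butyldimethylsilyloxy)-4-methylhex-4-enoate, via ketene acetal 5 (not isolated)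
Conditions: 4 (excess), EtCO2H (cat.), 140 °C, EtOH distilled off
Reagents that add atoms: none
Why: Johnson–Claisen rearrangement; the chair [3,3] transition state with CH2OTBS equatorial should give the (E)-trisubstituted alkene that becomes C13=C14.

Step 3
Reactants: 6 ethyl (E)-6-(tert-butyldimethylsilyloxy)-4-methylhex-4-enoate
Product: 7 (E)-6-(tert-butyldimethylsilyloxy)-4-methylhex-4-enoic acid
Conditions: LiOH·H2O, THF/H2O, 25 °C; then 1 M HCl to pH 4, 0 °C
Reagents that add atoms: lithium hydroxide, [Li+].[OH-]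
Why: Ester saponification; the primary TBS ether should survive the base and the brief cold acidification.

Step 4
Reactants: 7 (E)-6-(tert-butyldimethylsilyloxy)-4-methylhex-4-enoic acid
Product: 9 (E)-1-diazo-7-(tert-butyldimethylsilyloxy)-5-methylhept-5-en-2-one, via mixed anhydride 8 (not isolated)
Conditions: i-BuOCOCl, N-methylmorpholine, THF, −20 °C; then CH2N2, Et2O, 0 → 25 °C
Reagents that add atoms: diazomethane, C=[N+]=[N-]
Why: Arndt–Eistert-type acylation of diazomethane by the mixed carbonic anhydride gives the α-diazoketone without exposing the allylic silyl ether to HCl.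

Step 5
Reactants: 9 (E)-1-diazo-7-(tert-butyldimethylsilyloxy)-5-methylhept-5-en-2-one; 10 ethoxyacetylene
Product: 12 rac-3-ethoxy-4-[(E)-5-(tert-butyldimethylsilyloxy)-3-methylpent-3-enyl]cyclobut-2-en-1-one, via alkylketene 11 (not isolated)
Conditions: hν (λ > 300 nm), 10 (3 equiv), CH2Cl2, 20 °C
Reagents that add atoms: none
Why: Photochemical Wolff rearrangement gives the ketene, and its thermal [2+2] cycloaddition with the electron-rich alkyne (alkyne CH to the ketene carbonyl carbon) should give the 4-substituted 3-ethoxycyclobutenone; the ring stereocentre is racemic and is erased in step 8.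

Step 6
Reactants: 12 rac-3-ethoxy-4-[(E)-5-(tert-butyldimethylsilyloxy)-3-methylpent-3-enyl]cyclobut-2-en-1-one
Product: 14 rac-3-methyl-4-[(E)-5-(tert-butyldimethylsilyloxy)-3-methylpent-3-enyl]cyclobut-2-en-1-one, via lithium cyclobutenolate 13 (not isolated)
Conditions: MeLi, THF, −78 °C; then 1 M HCl, 0 °C
Reagents that add atoms: methyllithium, [Li]C; water, O
Why: 1,2-Addition of MeLi to the vinylogous ester carbonyl, then acid-promoted 1,3-carbonyl transposition with loss of ethanol, should give the 3-methylcyclobutenone whose methyl becomes C17.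

Step 7
Reactants: 15 2,2,6-trimethylcyclohexanone; 16 2,4,6-triisopropylbenzenesulfonyl hydrazide
Product: 17 2,2,6-trimethylcyclohexanone 2,4,6-triisopropylbenzenesulfonylhydrazone
Conditions: HCl (cat.), MeCN, 25 °C
Reagents that add atoms: none
Why: Acid-catalysed hydrazone formation; the triisopropylphenyl group is chosen because it resists ortho-lithiation in the Shapiro step.

Step 8
Reactants: 17 2,2,6-trimethylcyclohexanone 2,4,6-triisopropylbenzenesulfonylhydrazone; 14 rac-3-methyl-4-[(E)-5-(tert-butyldimethylsilyloxy)-3-methylpent-3-enyl]cyclobut-2-en-1-one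
Product: 22 rac-(5S*,9S*,10R*)-15-(tert-butyldimethylsilyloxy)labda-7,13E-dien-6-one, via vinyllithium 18 (not isolated), via lithium cyclobutenolate 19 (not isolated), via lithium trienolate 20 (not isolated), via lithium dienolate 21 (not isolated)
Conditions: 17 (1.3 equiv), n-BuLi (2.6 equiv), THF, −78 → 0 °C; 14, −78 → 25 °C, then 50 °C until 20 is consumed; AcOH, −78 °C
Reagents that add atoms: none
Why: Shapiro reaction of 17 (double deprotonation at the only α-CH, loss of sulfinate and N2) gives vinyllithium 18, which adds 1,2 to the strained carbonyl of 14 and makes the C5–C6 bond in cyclobutenolate 19. The oxido group accelerates the thermal conrotatory 4π opening of the C6–C9 σ bond and, because it rotates outward, forces the cyclohexenyl group inward, so trienolate 20 is born with C5 and C8 cis on C6=C7, the geometry needed for closure. Disrotatory 6π electrocyclization of 20 (six-membered all-carbon closure, the only ring closed) then makes the C9–C10 bond and the quaternary C10; the closest known reaction type is the ring expansion of cyclobutenones to cyclohexenones by alkenyllithium addition, 4π opening and 6π closure of the trienolate, and the triene has the substitution pattern of the thermal previtamin D to pyrocalciferol closure. C10 and C9 are created together, their relative configuration being fixed by the disrotatory mode and the C8=C9 geometry, with no bias between the two enantiomers; C9 is erased in step 10 and the enantiomer is selected in step 9. C5 is set when dienolate 21 is protonated from the α-face, anti to the axial methyls on C10 and C4, which gives the trans ring fusion, and base equilibration of this epimerisable centre would lead to the same isomer. The step needs 1,2- instead of 1,4-addition and cleavage of C6–C9 only: the β,β-disubstituted enone of 14 together with the hard organolithium secures the first, and the position of the ring double bond (C7=C8) allows no other electrocyclic opening.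

Step 9
Reactants: 22 rac-(5S*,9S*,10R*)-15-(tert-butyldimethylsilyloxy)labda-7,13E-dien-6-one
Product: 23 (5S,9S,10R)-15-(tert-butyldimethylsilyloxy)labda-7,13E-dien-6-one
Conditions: (R)-1-methyl-3,3-diphenyltetrahydro-1H,3H-pyrrolo[1,2-c][1,3,2]oxazaborole ((R)-Me-CBS, 0.2 equiv), catecholborane (0.6 equiv), toluene, −78 °C, run to about 55–60 % conversion; chromatography
Reagents that add atoms: none
Why: Kinetic resolution by Corey–Bakshi–Shibata reduction: with boron bound on the small vinylic C7–H side (C5 as the large group), the (R)-catalyst delivers hydride to the face that is the open α-face only in the enantiomer of 23, while in 23 it is the β-face shielded by the axial C10 and C4 methyls, so 23 should be recovered enriched and is separated from the alcohol.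

Step 10
Reactants: 23 (5S,9S,10R)-15-(tert-butyldimethylsilyloxy)labda-7,13E-dien-6-one
Product: 25 (5S,7S,10S)-15-(tert-butyldimethylsilyloxy)-7-hydroxylabda-8,13E-dien-6-one, via potassium dienolate 24 (not isolated)
Conditions: KN(SiMe3)2 (0.95 equiv), THF, −78 → 0 °C; 2-(phenylsulfonyl)-3-phenyloxaziridine, −78 °C; AcOH
Reagents that add atoms: 2-(phenylsulfonyl)-3-phenyloxaziridine, O=S(=O)(c1ccccc1)N1OC1c1ccccc1
Why: Equilibrating enolisation (slight deficit of base) should give the more substituted endocyclic 6,8-dienolate by loss of H9, and oxygen transfer from the N-sulfonyloxaziridine occurs at the α-carbon C7 from the α-face, anti to the angular methyl (as in α-face additions to steroidal ring B dienes), which sets 7α-OH and the C8=C9 bond together.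

Step 11
Reactants: 25 (5S,7S,10S)-15-(tert-butyldimethylsilyloxy)-7-hydroxylabda-8,13E-dien-6-one
Product: 26 (5S,6S,7S,10S)-15-(tert-butyldimethylsilyloxy)labda-8,13E-diene-6,7-diol
Conditions: NaBH4, MeOH/THF, −20 °C
Reagents that add atoms: none
Why: Hydride adds to the C6 ketone from the α-face because the β-face is closed by the syn-axial C10 and C4β methyls (the 7α-hydroxyl can also deliver borohydride on that face), which should give the axial 6β-alcohol and the trans-diaxial diol.

Step 12
Reactants: 26 (5S,6S,7S,10S)-15-(tert-butyldimethylsilyloxy)labda-8,13E-diene-6,7-diol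
Product: 27 (5S,6S,7S,10S)-15-(tert-butyldimethylsilyloxy)-7-(triethylsilyloxy)labda-8,13E-dien-6-ol
Conditions: Et3SiCl, imidazole, CH2Cl2, 0 °C
Reagents that add atoms: chlorotriethylsilane, CC[Si](Cl)(CC)CC
Why: Selective silylation of the less hindered allylic 7α-hydroxyl; the 6β-hydroxyl lies between two syn-axial methyls and should not react at 0 °C.

Step 13
Reactants: 27 (5S,6S,7S,10S)-15-(tert-butyldimethylsilyloxy)-7-(triethylsilyloxy)labda-8,13E-dien-6-ol; 28 3-methylbutanoyl chloride
Product: 29 (5S,6S,7S,10S)-15-(tert-butyldimethylsilyloxy)-7-(triethylsilyloxy)labda-8,13E-dien-6-yl 3-methylbutanoate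
Conditions: LiN(SiMe3)2, THF, −78 °C; 28, −78 → 0 °C
Reagents that add atoms: none
Why: Acylation of the hindered axial alcohol through its lithium alkoxide; the trans-diaxial arrangement of O6 and O7 should prevent silyl migration.

Step 14
Reactants: 29 (5S,6S,7S,10S)-15-(tert-butyldimethylsilyloxy)-7-(triethylsilyloxy)labda-8,13E-dien-6-yl 3-methylbutanoate
Product: 30 (5S,6S,7S,10S)-7,15-dihydroxylabda-8,13E-dien-6-yl 3-methylbutanoate (CNP0173680.1)
Conditions: HF·pyridine, pyridine/THF, 0 → 25 °C
Reagents that add atoms: none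
Why: Buffered fluoride cleavage of both silyl ethers leaves the ester and the allylic alcohol untouched, and acyl migration from O6 to O7 is geometrically disfavoured in the trans-diaxial diol.

## Compound list

1 | (tert-butyldimethylsilyloxy)acetaldehyde | O=CCO[Si](C)(C)C(C)(C)C | starting material
2 | isopropenylmagnesium bromide | CC(=C)[Mg]Br | starting material
3 | rac-1-(tert-butyldimethylsilyloxy)-3-methylbut-3-en-2-ol | CC(=C)C(O)CO[Si](C)(C)C(C)(C)C | intermediate
4 | triethyl orthoacetate | CC(OCC)(OCC)OCC | starting material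
5 | mixed ketene acetal (1-ethoxyvinyl ether of 3) | C=C(OCC)OC(CO[Si](C)(C)C(C)(C)C)C(C)=C | intermediate
6 | ethyl (E)-6-(tert-butyldimethylsilyloxy)-4-methylhex-4-enoate | CCOC(=O)CC/C(C)=C/CO[Si](C)(C)C(C)(C)C | intermediate
7 | (E)-6-(tert-butyldimethylsilyloxy)-4-methylhex-4-enoic acid | OC(=O)CC/C(C)=C/CO[Si](C)(C)C(C)(C)C | intermediate
8 | isobutyl carbonic mixed anhydride of 7 | CC(C)COC(=O)OC(=O)CC/C(C)=C/CO[Si](C)(C)C(C)(C)C | intermediate
9 | (E)-1-diazo-7-(tert-butyldimethylsilyloxy)-5-methylhept-5-en-2-one | [N-]=[N+]=CC(=O)CC/C(C)=C/CO[Si](C)(C)C(C)(C)C | intermediate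
10 | ethoxyacetylene | C#COCC | starting material
11 | (E)-7-(tert-butyldimethylsilyloxy)-5-methylhepta-1,5-dien-1-one (alkylketene) | O=C=CCC/C(C)=C/CO[Si](C)(C)C(C)(C)C | intermediate
12 | rac-3-ethoxy-4-[(E)-5-(tert-butyldimethylsilyloxy)-3-methylpent-3-enyl]cyclobut-2-en-1-one | CCOC1=CC(=O)C1CC/C(C)=C/CO[Si](C)(C)C(C)(C)C | intermediate
13 | lithium 3-ethoxy-1-methyl-4-[(E)-5-(tert-butyldimethylsilyloxy)-3-methylpent-3-enyl]cyclobut-2-en-1-olate (racemic, diastereomers) | CCOC1=CC(C)(O[Li])C1CC/C(C)=C/CO[Si](C)(C)C(C)(C)C | intermediate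
14 | rac-3-methyl-4-[(E)-5-(tert-butyldimethylsilyloxy)-3-methylpent-3-enyl]cyclobut-2-en-1-one | CC1=CC(=O)C1CC/C(C)=C/CO[Si](C)(C)C(C)(C)C | intermediate
15 | 2,2,6-trimethylcyclohexanone | CC1CCCC(C)(C)C1=O | starting material
16 | 2,4,6-triisopropylbenzenesulfonyl hydrazide | NNS(=O)(=O)c1c(C(C)C)cc(C(C)C)cc1C(C)C | starting material
17 | 2,2,6-trimethylcyclohexanone 2,4,6-triisopropylbenzenesulfonylhydrazone | CC1CCCC(C)(C)C1=NNS(=O)(=O)c1c(C(C)C)cc(C(C)C)cc1C(C)C | intermediate
18 | 2,6,6-trimethylcyclohex-1-enyllithium | [Li]C1=C(C)CCCC1(C)C | intermediate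
19 | lithium 3-methyl-1-(2,6,6-trimethylcyclohex-1-enyl)-4-[(E)-5-(tert-butyldimethylsilyloxy)-3-methylpent-3-enyl]cyclobut-2-en-1-olate (racemic, diastereomers) | CC1=CC(O[Li])(C2=C(C)CCCC2(C)C)C1CC/C(C)=C/CO[Si](C)(C)C(C)(C)C | intermediate
20 | lithium trienolate, O-lithio (1E,5E)-8-(tert-butyldimethylsilyloxy)-3,6-dimethyl-1-(2,6,6-trimethylcyclohex-1-enyl)octa-1,3,6-trien-1-ol (C5 and C8 cis on C6=C7; C8=C9 geometry open) | [Li]O/C(=C/C(C)=CCC/C(C)=C/CO[Si](C)(C)C(C)(C)C)C1=C(C)CCCC1(C)C | intermediate
21 | lithium 5,7-dien-6-olate of 22 (racemic) | CC1=CC(O[Li])=C2C(C)(C)CCC[C@]2(C)[C@H]1CC/C(C)=C/CO[Si](C)(C)C(C)(C)C.CC1=CC(O[Li])=C2C(C)(C)CCC[C@@]2(C)[C@@H]1CC/C(C)=C/CO[Si](C)(C)C(C)(C)C | intermediate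
22 | rac-(5S*,9S*,10R*)-15-(tert-butyldimethylsilyloxy)labda-7,13E-dien-6-one | CC1=CC(=O)[C@H]2C(C)(C)CCC[C@]2(C)[C@H]1CC/C(C)=C/CO[Si](C)(C)C(C)(C)C.CC1=CC(=O)[C@@H]2C(C)(C)CCC[C@@]2(C)[C@@H]1CC/C(C)=C/CO[Si](C)(C)C(C)(C)C | intermediate
23 | (5S,9S,10R)-15-(tert-butyldimethylsilyloxy)labda-7,13E-dien-6-one | CC1=CC(=O)[C@H]2C(C)(C)CCC[C@]2(C)[C@H]1CC/C(C)=C/CO[Si](C)(C)C(C)(C)C | intermediate
24 | potassium (5S,10S)-15-(tert-butyldimethylsilyloxy)labda-6,8,13E-trien-6-olate | CC1=C(CC/C(C)=C/CO[Si](C)(C)C(C)(C)C)[C@@]2(C)CCCC(C)(C)[C@@H]2C(O[K])=C1 | intermediate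
25 | (5S,7S,10S)-15-(tert-butyldimethylsilyloxy)-7-hydroxylabda-8,13E-dien-6-one (7α-OH) | CC1=C(CC/C(C)=C/CO[Si](C)(C)C(C)(C)C)[C@@]2(C)CCCC(C)(C)[C@@H]2C(=O)[C@H]1O | intermediate
26 | (5S,6S,7S,10S)-15-(tert-butyldimethylsilyloxy)labda-8,13E-diene-6,7-diol (6β,7α) | CC1=C(CC/C(C)=C/CO[Si](C)(C)C(C)(C)C)[C@@]2(C)CCCC(C)(C)[C@@H]2[C@H](O)[C@H]1O | intermediate
27 | (5S,6S,7S,10S)-15-(tert-butyldimethylsilyloxy)-7-(triethylsilyloxy)labda-8,13E-dien-6-ol | CC1=C(CC/C(C)=C/CO[Si](C)(C)C(C)(C)C)[C@@]2(C)CCCC(C)(C)[C@@H]2[C@H](O)[C@H]1O[Si](CC)(CC)CC | intermediate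
28 | 3-methylbutanoyl chloride (isovaleryl chloride) | CC(C)CC(Cl)=O | starting material
29 | (5S,6S,7S,10S)-15-(tert-butyldimethylsilyloxy)-7-(triethylsilyloxy)labda-8,13E-dien-6-yl 3-methylbutanoate | CC1=C(CC/C(C)=C/CO[Si](C)(C)C(C)(C)C)[C@@]2(C)CCCC(C)(C)[C@@H]2[C@H](OC(=O)CC(C)C)[C@H]1O[Si](CC)(CC)CC | intermediate
30 | (5S,6S,7S,10S)-7,15-dihydroxylabda-8,13E-dien-6-yl 3-methylbutanoate (6β-ester, 7α-OH) | CC1=C(CC/C(C)=C/CO)[C@@]2(C)CCCC(C)(C)[C@@H]2[C@H](OC(=O)CC(C)C)[C@H]1O | target

## Step count and risks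

Total steps: 14. Longest linear sequence: 13 steps (1–6, then 8–14).

**Step 8.** The disrotatory closure of the congested trienolate (inward methyl on the C10 terminus) may be too slow at temperatures a lithium enolate tolerates, so that reversible [1,7]-hydrogen shift, proton transfer or γ-deprotonation of 14 compete with ring closure. The fallback sets out from 14 and 17. Vinyllithium 18 is made as before and added to 14 at −78 °C, but the alkoxide is protonated cold (AcOH) and the tertiary 3-methyl-1-(2,6,6-trimethylcyclohexenyl)cyclobutenol F1 is isolated. N-(Trimethylsilyl)imidazole converts it into the trimethylsilyl ether F2. Heating F2 in toluene at 140–160 °C in a sealed tube should bring about the neutral conrotatory opening (siloxy group outward) and the thermal disrotatory closure known from the previtamin D series, which overtakes the reversible hydrogen shift at this temperature, to give the racemic silyl dienol ether F3. Hydrolysis of F3 with 1 M HCl in THF returns the route at 22.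

**Step 9.** The rate difference between the two enantiomers may be too small, or the sense of the catalyst may be reversed if the alkene side behaves as the large group. The fallback sets out from 22. Reduction with NaBH4/CeCl3·7H2O in MeOH (Luche) gives the racemic 6β-allylic alcohol F4. Acylation with (1S)-camphanic chloride (4-dimethylaminopyridine, pyridine) gives two diastereomeric esters that are separated by chromatography or crystallisation; the wanted one is the camphanate F5. Saponification (LiOH, THF/MeOH/H2O) releases the enantiopure allylic alcohol F6, and MnO2 in CH2Cl2 oxidises F6 back to the enone, which returns the route at 23.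

**Step 10.** Enolisation may go towards the C17 methyl or C5 instead of C9, or the oxidant may attack the β-face. The fallback sets out from 23. Me3SiCl/NaI/Et3N in MeCN under equilibrating conditions gives the trimethylsilyl 6,8-dienol ether F7, whose double-bond positions can be verified before use. MeLi in THF at 0 °C cleaves the Si–O bond to the lithium 6,8-dienolate F8, which is oxidised at −78 °C with the same N-sulfonyloxaziridine; this returns the route at 25.

Further compounds
F1 | step 8 | 3-methyl-1-(2,6,6-trimethylcyclohex-1-enyl)-4-[(E)-5-(tert-butyldimethylsilyloxy)-3-methylpent-3-enyl]cyclobut-2-en-1-ol (racemic, diastereomers) | CC1=CC(O)(C2=C(C)CCCC2(C)C)C1CC/C(C)=C/CO[Si](C)(C)C(C)(C)C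
F2 | step 8 | trimethylsilyl ether of F1 | CC1=CC(O[Si](C)(C)C)(C2=C(C)CCCC2(C)C)C1CC/C(C)=C/CO[Si](C)(C)C(C)(C)C
F3 | step 8 | rac-(9S*,10R*)-15-(tert-butyldimethylsilyloxy)-6-(trimethylsilyloxy)labda-5,7,13E-triene | CC1=CC(O[Si](C)(C)C)=C2C(C)(C)CCC[C@]2(C)[C@H]1CC/C(C)=C/CO[Si](C)(C)C(C)(C)C.CC1=CC(O[Si](C)(C)C)=C2C(C)(C)CCC[C@@]2(C)[C@@H]1CC/C(C)=C/CO[Si](C)(C)C(C)(C)C
F4 | step 9 | rac-(5S*,6R*,9S*,10R*)-15-(tert-butyldimethylsilyloxy)labda-7,13E-dien-6-ol | CC1=C[C@@H](O)[C@H]2C(C)(C)CCC[C@]2(C)[C@H]1CC/C(C)=C/CO[Si](C)(C)C(C)(C)C.CC1=C[C@H](O)[C@@H]2C(C)(C)CCC[C@@]2(C)[C@@H]1CC/C(C)=C/CO[Si](C)(C)C(C)(C)C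
F5 | step 9 | (5S,6R,9S,10R)-15-(tert-butyldimethylsilyloxy)labda-7,13E-dien-6-yl (1S)-camphanate | CC1=C[C@@H](OC(=O)[C@@]34CC[C@@](C)(C(=O)O3)C4(C)C)[C@H]2C(C)(C)CCC[C@]2(C)[C@H]1CC/C(C)=C/CO[Si](C)(C)C(C)(C)C
F6 | step 9 | (5S,6R,9S,10R)-15-(tert-butyldimethylsilyloxy)labda-7,13E-dien-6-ol | CC1=C[C@@H](O)[C@H]2C(C)(C)CCC[C@]2(C)[C@H]1CC/C(C)=C/CO[Si](C)(C)C(C)(C)C
F7 | step 10 | (5S,10S)-15-(tert-butyldimethylsilyloxy)-6-(trimethylsilyloxy)labda-6,8,13E-triene | CC1=C(CC/C(C)=C/CO[Si](C)(C)C(C)(C)C)[C@@]2(C)CCCC(C)(C)[C@@H]2C(O[Si](C)(C)C)=C1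
F8 | step 10 | lithium (5S,10S)-15-(tert-butyldimethylsilyloxy)labda-6,8,13E-trien-6-olate | CC1=C(CC/C(C)=C/CO[Si](C)(C)C(C)(C)C)[C@@]2(C)CCCC(C)(C)[C@@H]2C(O[Li])=C1
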